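A small charge of starting material, c(starting material) = 0.064 M, divides between enzyme and protic impurity, and what I watch in a repeat is the share of target in target plus over-reaction product at the end.

common to all: enzyme 0.01 mol%

| flask | starting material | second substrate | protic impurity | remark | time |
|---|---|---|---|---|---|
| red | 0.064 M | 1 equiv | 0.064 M | run made earlier |  |
| violet | 0.032 M | 1 equiv | 0.064 M | run made earlier |  |
| green | 0.13 M | 1 equiv | 0.064 M | run made earlier |  |
| winter | 0.064 M (fed, over 10 min) | 1.00 equiv | 0.0640 M | all else is in the flask from the start; the feed brings no volume worth counting | 15 min |
| dawn | 0.064 M | 1.00 equiv | 0.0640 M | everything together at the start | 15 min |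
| midnight | 0.064 M | 1.00 equiv (fed, over 10 min) | 0.0640 M | all else is in the flask from the start; the feed brings no volume worth counting | 15 min |

- red (time / min: target / %, over-reaction product / %, starting material / %): 1.33: 19.6, 2.7, 2.1; 4.00: 12.7, 12.4, 0; 8.00: 5.2, 19.0, 0.1; 10.0: 3.2, 20.9, 0.5; 15.0: 0.9, 23.4, 0
- violet (time / min: target / %, over-reaction product / %, starting material / %): 1.50: 11.5, 2.1, 0.3; 5.00: 5.4, 8.1, 0.3; 8.00: 3.2, 11.2, 0.3; 12.0: 1.2, 11.4, 0.3; 20.0: 0.1, 13.3, 0.1
- green (time / min: target / %, over-reaction product / %, starting material / %): 1.33: 31.3, 3.8, 17.3; 2.50: 38.3, 13.2, 0; 5.00: 22.9, 28.6, 0; 10.0: 7.6, 43.1, 0; 20.0: 0.7, 49.5, 0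

(readings scatter by 0.3 percentage points)

- the best flask by share of target in target plus over-reaction product; "all alike" if 1.5 percentage points covers them all (winter / dawn / midnight / all alike)
- share of target in target plus over-reaction product at the end, winter
- share of target in target plus over-reaction product at the end, dawn
- share of target in target plus over-reaction product at the end, midnight

- steps under discussion: starting material + enzyme <-> complex A; complex A -> enzyme + target; second substrate + enzyme <-> complex B; complex B -> enzyme + second product; starting material -> decomposition product; target -> over-reaction product; starting material + protic impurity -> quenched substrate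

First I ask which inputs this share needs. An error in the yield cancels in the share as long as the timing of formation stays, so the plateaus can be rough. What counts is the age of the target when read. Target lost at first order with rate constant k survives an age a as exp(−k·a), so the share is the mean of that survival over the ages present. The zero of my scale is target formed at the very start, with share exp(−k·t).

So k must be known well. The green run reads 0.216 min⁻¹, the loss constant of target, and the red run reads 0.230 min⁻¹. That gap moves the zero from 3.94 % to 3.19 %. I keep the green value, because its target reading is larger than the red run's at the same time.

Timing comes next. The red run, whose charges dawn repeats, holds 2.1 % starting material at 1.33 min, so I place dawn between 3.94 % and 5.25 %. Midnight has starting material and enzyme together from the start, so I give it the same band.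

In winter the feed brings 0.006400 M min⁻¹, slower than the 0.0808 M min⁻¹ at which the green run, on average up to its first reading, consumed starting material by all routes. I therefore assume that target forms evenly along the feed, and with t the time of reading and tf the feed time, the mean survival [exp(−k(t−tf)) − exp(−k·t)]/(k·tf) gives 14.0 %, higher than the top of my band for dawn.

The forecast names winter, with 13.3 %, 4.1 % and 4.2 % for winter, dawn and midnight: “Share depends only on when target forms”.

The flasks give winter as best, with 15.8 % for winter, 5.00 % for dawn and 4.79 % for midnight.

    starting material + enzyme ⇌ complex A (K = 230 M⁻¹, k = 68000 M⁻¹ s⁻¹)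
    complex A → enzyme + target (k = 65.0 s⁻¹)
    second substrate + enzyme ⇌ complex B (K = 380 M⁻¹, k = 3.40 × 10⁵ M⁻¹ s⁻¹)
    complex B → enzyme + second product (k = 500 s⁻¹)
    starting material → decomposition product (k = 1.30 × 10⁻⁵ s⁻¹)
    target → over-reaction product (k = 0.00350 s⁻¹)
    starting material + protic impurity → quenched substrate (k = 1.00 M⁻¹ s⁻¹)

Winter stands 1.8 percentage points above my 14.0 %. The neighbouring flask is winter read at 10.0 min, as the feed ends. With even formation the ages of target there run from zero to tf, so with the same k the mean survival is [one minus exp(−k·tf)]/(k·tf), which gives 41.0 %. That neighbour holds 24.7 % target and 31.3 % over-reaction product, a share of 44.1 %.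

The data are calculated with constants of no real substance; noise was put on by code.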